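**Plan**

1. Locants: C1 benzoyl bridgehead, C5 geranyl bridgehead, C2/C4/C9 cage ketones, C3 quaternary carbon between C2 and C4, C6 CH2, C7 CH, C8 CMe2, C10 CH2 on C7, C11 CH on C3, C12 CMe2, C13 ketone and C14 CH2 of the cyclopentanone.
2. Retrosynthetic cuts, in order: C1–COPh; C11–C12 (cyclopentanone); C3–C11 and C10–C11 (two-carbon bridge); C3–C14; C5–C4 and C1–C2 (ring A, a malonyl unit); last C1–C8 and C6–C7 of ring B as a (4+2) disconnection.
3. Enabling feature: ring B (C9, C1, C8, C7, C6, C5) is a cyclohexanone in which C8Me2–C7H(C10) is the skeleton of 3-methylbut-2-enal and C1–C9(O)–C5(geranyl)–C6 that of a 2-silyloxy-3-geranylbutadiene, so one cycloaddition gives the ring with its C9=C5 enol ether in place.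
4. Forward order: ring B (Diels–Alder), ring A (Effenberger cyclisation), C3 side chain, the C3–C11–C10–C7 bridge (aldol lock and release of C7, one-carbon homologation, aldol, dehydration), the cyclopentanone (5-exo radical closure), then the benzoyl group.
5. Stereochemistry: the catalyst sets C7; ring A forms trans to the C7 side chain and fixes C5 and C1; C7 is then inverted through a reversible aldol cage; C3 follows from the bridge, and C11 from attack anti to the C8 methyl groups.

Key step: step 3

Remark: the cationic oxazaborolidine is assumed to shield the enal face next to its C3 phenyl group (formyl C–H···O binding model), which makes the (R)-configured catalyst the one expected to give (S)-6.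
Remark: 1,3-diketones with a free C3–H are drawn as one enol tautomer; the carbinol centres C10 in 15 and C11 in 20 and the enol ether geometry in 18 are left undefined because both forms converge in the next steps.

**Route**

Step 1
Reactants: 1 geranylacetone; 2 paraformaldehyde
Product: 3 (5E)-6,10-dimethyl-3-methylideneundeca-5,9-dien-2-one
Conditions: (CH2O)n, iPr2NH2+ CF3CO2−, CF3CO2H (10 mol %), THF, reflux
Reagents that add atoms: 2 paraformaldehyde (as formaldehyde), C=O
Why: Acid-mediated Mannich condensation and elimination (α-methylenation) runs through the more substituted enol of the methyl ketone, so the methylene group should enter at the CH2 and not at the methyl group.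

Step 2
Reactants: 3 (5E)-6,10-dimethyl-3-methylideneundeca-5,9-dien-2-one
Product: 4 2-(triisopropylsilyloxy)-3-geranylbuta-1,3-diene
Conditions: iPr3SiOSO2CF3, Et3N, CH2Cl2, 0 °C
Reagents that add atoms: triisopropylsilyl trifluoromethanesulfonate, CC(C)[Si](C(C)C)(C(C)C)OS(=O)(=O)C(F)(F)F
Why: Soft enolisation of the methyl group, the only α-position left, and O-silylation (silyl enol ether formation) should give the cross-conjugated 2-silyloxydiene, the bulky silyl group being chosen to survive the acidic catalyst of step 3.

Step 3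
Reactants: 4 2-(triisopropylsilyloxy)-3-geranylbuta-1,3-diene; 5 3-methylbut-2-enal
Product: 6 (1S)-3-geranyl-6,6-dimethyl-4-(triisopropylsilyloxy)cyclohex-3-ene-1-carbaldehyde (ring B; C7 is S, epimeric to the target)
Conditions: (R)-3,3-diphenyl-1-(2-methylphenyl)tetrahydro-1H,3H-pyrrolo[1,2-c][1,3,2]oxazaborole·HN(SO2CF3)2 (20 mol %), CH2Cl2, −40 → −20 °C
Reagents that add atoms: 5 3-methylbut-2-enal, CC(C)=CC=O
Why: The protonated oxazaborolidine binds the enal at oxygen and lowers its LUMO, so the electron-rich diene adds in an asynchronous concerted (4+2) cycloaddition in which the diene terminus next to the siloxy carbon (C1) bonds first to the β-carbon C8 and C6–C7 follows. The closest known reaction type is the cationic oxazaborolidine-catalysed Diels–Alder reaction of 2-(triisopropylsilyloxy)buta-1,3-diene with enals, enones and acrylates. Ring B is closed by intermolecular (4+2) cycloaddition, both ring bonds (C1–C8 and C6–C7) forming in the one step and leaving the C9=C5 silyl enol ether. The single new stereocentre C7 is controlled by the catalyst, which shields one face of the s-trans enal; endo or exo approach is irrelevant because C8 carries two identical methyl groups. The step needs para regioselectivity and enal-face selectivity: the 2-silyloxy group makes C1 the nucleophilic terminus, and the 2,3-disubstitution holds the diene s-cis, which should offset the low reactivity of the β,β-disubstituted enal.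

Step 4
Reactants: 6 ring B aldehyde
Product: 7 [(1S)-3-geranyl-6,6-dimethyl-4-(triisopropylsilyloxy)cyclohex-3-en-1-yl]methanol
Conditions: NaBH4, MeOH/THF, 0 °C
Reagents that add atoms: none
Why: Chemoselective borohydride reduction of the aldehyde leaves the silyl enol ether and the trisubstituted alkenes untouched and takes C10 to an oxidation level that can be carried through acid chloride chemistry.

Step 5
Reactants: 7 ring B alcohol
Product: 8 [(1S)-3-geranyl-6,6-dimethyl-4-(triisopropylsilyloxy)cyclohex-3-en-1-yl]methyl acetate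
Conditions: Ac2O, pyridine, 4-(dimethylamino)pyridine (5 mol %), CH2Cl2, 0 °C → rt
Reagents that add atoms: acetic anhydride, CC(=O)OC(C)=O
Why: Nucleophile-catalysed acylation of the primary alcohol gives an acetate that is inert to malonyl dichloride.

Step 6
Reactants: 8 ring B acetate; 9 malonyl dichloride
Product: 11 5-geranyl-7-exo-(hydroxymethyl)-8,8-dimethylbicyclo[3.3.1]nonane-2,4,9-trione (enol form), via trione acetate 10 (not isolated)
Conditions: ClCOCH2COCl (3 equiv), Et2O, −20 °C → rt; then KOH, benzyltriethylammonium chloride, H2O, rt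
Reagents that add atoms: 9 malonyl dichloride, O=C(Cl)CC(=O)Cl
Why: In this Effenberger cyclisation the silyl enol ether is C-acylated at C5 and the second acid chloride then acylates C1, closing ring A trans to the pseudo-equatorial C7 side chain so that C7 relays its configuration to C5 and C1; the aqueous KOH treatment that converts O-acylated material to the trione should also saponify the acetate.

Step 7
Reactants: 11 bicyclic trione alcohol; 12 1-bromo-3-methylbutan-2-one
Product: 13 3-(3-methyl-2-oxobutyl)-5-geranyl-7-exo-(hydroxymethyl)-8,8-dimethylbicyclo[3.3.1]nonane-2,4,9-trione (enol form)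
Conditions: K2CO3, CHCl3, rt
Reagents that add atoms: 12 1-bromo-3-methylbutan-2-one, CC(C)C(=O)CBr
Why: SN2 alkylation of the cyclic 1,3-diketone enolate by an α-bromo ketone, a pairing known to favour carbon over oxygen, should attach C14–C13–C12 to C3 and leave C3 enolisable.

Step 8
Reactants: 13 C3-alkylated trione alcohol
Product: 15 adamantane aldol (3-(3-methyl-2-oxobutyl)-5-geranyl-10-hydroxy-8,8-dimethyl cage 2,4,9-trione with C10 bridging C3 and C7), via exo aldehyde 14 (not isolated)
Conditions: Dess–Martin periodinane, NaHCO3, CH2Cl2, 0 °C → rt; then 1,8-diazabicyclo[5.4.0]undec-7-ene (20 mol %), rt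
Reagents that add atoms: none
Why: Dess–Martin oxidation gives the C7-exo aldehyde, and base-mediated enolisation equilibrates C7 so that only the C7-endo epimer can undergo the intramolecular aldol addition of C3 to C10, which locks the inverted C7 configuration in an adamantane cage of the kind known for caged acylphloroglucinol aldols.

Step 9
Reactants: 15 adamantane aldol; 16 [2-(trimethylsilyl)ethoxymethyl]triphenylphosphonium chloride
Product: 18 C7-endo 2-[2-(trimethylsilyl)ethoxy]ethenyl bicyclic diketone (enol form, E/Z mixture), via endo aldehyde 17 (not isolated)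
Conditions: KN(SiMe3)2 (1.05 equiv), THF, −78 → 0 °C; then Ph3P=CHOCH2CH2SiMe3 (from 16 and KN(SiMe3)2), THF, −78 → 0 °C
Reagents that add atoms: 16 [2-(trimethylsilyl)ethoxymethyl]triphenylphosphonium chloride, C[Si](C)(C)CCOC[P+](c1ccccc1)(c1ccccc1)c1ccccc1.[Cl-]
Why: Proposed new method: deprotonation of the cage carbinol gives a potassium alkoxide whose retro-aldol fragmentation is driven by formation of the stabilised 1,3-diketonate and releases the aldehyde only as its C7-endo epimer 17, which the non-stabilised ylide should capture by Wittig olefination faster than it enolises, so that the inverted C7 configuration is carried into the enol ether; the closest known reaction types are the Wittig olefination of lactols through their open hydroxy aldehyde form and the base-induced retro-aldol cleavage of β-hydroxy-1,3-diketones.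

Step 10
Reactants: 18 C7-endo enol ether
Product: 20 homoadamantane aldol (11-hydroxy cage 2,4,9-trione with C3–C11–C10–C7 bridge and 3-methyl-2-oxobutyl group on C3), via homologated endo aldehyde 19 (not isolated)
Conditions: Bu4NF, THF, 0 → 40 °C
Reagents that add atoms: none
Why: Fluoride-induced β-elimination of the 2-(trimethylsilyl)ethyl enol ether unveils the C11 aldehyde without acid, and intramolecular aldol addition of the C3 diketonate closes the seven-membered ring, the tether from C7 forcing C11 onto the endo face of C3 and so fixing the quaternary stereocentre C3.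

Step 11
Reactants: 20 homoadamantane aldol
Product: 21 homoadamant-10-ene triketone (cis C10=C11, 3-methyl-2-oxobutyl group on C3)
Conditions: methyl N-(triethylammoniosulfonyl)carbamate (Burgess reagent), toluene, 70 °C
Reagents that add atoms: none
Why: Burgess dehydration (syn elimination through the sulfamate ester) can only take a hydrogen from C10 because C3 is quaternary, and its neutral conditions should avoid retro-aldol cleavage.

Step 12
Reactants: 21 homoadamantene triketone
Product: 23 C12 bromide (3-(3-bromo-3-methyl-2-oxobutyl) homoadamantene triketone), via silyl enol ether 22 (not isolated)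
Conditions: Me3SiOSO2CF3, Et3N, CH2Cl2, 0 °C → rt; then N-bromosuccinimide, THF, −78 °C
Reagents that add atoms: N-bromosuccinimide, BrN1C(=O)CCC1=O
Why: The only enolisable ketone is silylated under equilibrating conditions toward its more substituted α-carbon C12 (C14 is neopentyl), and electrophilic bromination of the silyl enol ether should be far faster than attack on the alkenes at low temperature.

Step 13
Reactants: 23 C12 bromide
Product: 24 1-debenzoyl target (tetracyclic tetraketone with C1–H)
Conditions: Bu3SnH (slow addition), 2,2'-azobis(2-methylpropionitrile) (10 mol %), benzene, 80 °C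
Reagents that add atoms: none
Why: Tin-mediated 5-exo-trig radical cyclisation of the tertiary α-keto radical onto C11 forms the cyclopentanone (6-endo closure is excluded by the cage), attack on the alkene face remote from the C8 methyl groups should set C11, and the C10 radical is reduced to CH2.

Step 14
Reactants: 24 1-debenzoyl target; 25 benzoyl chloride
Product: 28 CNP0110281.1 (target), via cyclopentanone silyl enol ether 26 (not isolated), via benzoylated silyl enol ether 27 (not isolated)
Conditions: Me3SiCl, LiN(iPr)2, THF, −78 °C; lithium 2,2,6,6-tetramethylpiperidide, −78 → −40 °C; PhCOCl, −78 °C; 1 M HCl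
Reagents that add atoms: 25 benzoyl chloride, O=C(Cl)c1ccccc1
Why: After in situ protection of the cyclopentanone as its silyl enol ether, the bridgehead C1–H between the C2 and C9 carbonyls is removed by the hindered amide (bridgehead metalation of a bicyclo[3.3.1]nonane polyketone) and the carbanion is C-acylated, the cage holding the C1 configuration.

**Compound list**

1 | geranylacetone, (5E)-6,10-dimethylundeca-5,9-dien-2-one | CC(C)=CCC/C(C)=C/CCC(C)=O | starting material
2 | paraformaldehyde (formaldehyde source) | C=O | starting material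
3 | (5E)-6,10-dimethyl-3-methylideneundeca-5,9-dien-2-one | CC(C)=CCC/C(C)=C/CC(=C)C(C)=O | intermediate
4 | 2-(triisopropylsilyloxy)-3-geranylbuta-1,3-diene | C=C(O[Si](C(C)C)(C(C)C)C(C)C)C(=C)C/C=C(\C)CCC=C(C)C | intermediate
5 | 3-methylbut-2-enal | CC(C)=CC=O | starting material
6 | (1S)-3-geranyl-6,6-dimethyl-4-(triisopropylsilyloxy)cyclohex-3-ene-1-carbaldehyde | CC(C)=CCC/C(C)=C/CC1=C(O[Si](C(C)C)(C(C)C)C(C)C)CC(C)(C)[C@@H](C=O)C1 | intermediate
7 | [(1S)-3-geranyl-6,6-dimethyl-4-(triisopropylsilyloxy)cyclohex-3-en-1-yl]methanol | CC(C)=CCC/C(C)=C/CC1=C(O[Si](C(C)C)(C(C)C)C(C)C)CC(C)(C)[C@@H](CO)C1 | intermediate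
8 | [(1S)-3-geranyl-6,6-dimethyl-4-(triisopropylsilyloxy)cyclohex-3-en-1-yl]methyl acetate | CC(C)=CCC/C(C)=C/CC1=C(O[Si](C(C)C)(C(C)C)C(C)C)CC(C)(C)[C@@H](COC(C)=O)C1 | intermediate
9 | malonyl dichloride | O=C(Cl)CC(=O)Cl | starting material
10 | 7-exo-(acetoxymethyl)-5-geranyl-8,8-dimethylbicyclo[3.3.1]nonane-2,4,9-trione, enol form | CC(C)=CCC/C(C)=C/C[C@@]12C[C@H](COC(C)=O)C(C)(C)[C@@H](C(=O)C=C1O)C2=O | intermediate (not isolated)
11 | 5-geranyl-7-exo-(hydroxymethyl)-8,8-dimethylbicyclo[3.3.1]nonane-2,4,9-trione, enol form | CC(C)=CCC/C(C)=C/C[C@@]12C[C@H](CO)C(C)(C)[C@@H](C(=O)C=C1O)C2=O | intermediate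
12 | 1-bromo-3-methylbutan-2-one | CC(C)C(=O)CBr | starting material
13 | 3-(3-methyl-2-oxobutyl) derivative of 11, enol form | CC(C)=CCC/C(C)=C/C[C@@]12C[C@H](CO)C(C)(C)[C@@H](C(=O)C(CC(=O)C(C)C)=C1O)C2=O | intermediate
14 | C7-exo aldehyde from 13, enol form | CC(C)=CCC/C(C)=C/C[C@@]12C[C@H](C=O)C(C)(C)[C@@H](C(=O)C(CC(=O)C(C)C)=C1O)C2=O | intermediate (not isolated)
15 | adamantane aldol: C3–C10 bond, C10 carbinol (epimers), C7 inverted, 3-methyl-2-oxobutyl on C3 | CC(C)=CCC/C(C)=C/C[C@@]12C[C@H]3C(O)[C@@](CC(=O)C(C)C)(C1=O)C(=O)[C@@H](C2=O)C3(C)C | intermediate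
16 | [2-(trimethylsilyl)ethoxymethyl]triphenylphosphonium chloride | C[Si](C)(C)CCOC[P+](c1ccccc1)(c1ccccc1)c1ccccc1.[Cl-] | starting material
17 | C7-endo aldehyde (ring-opened form of 15), enol form | CC(C)=CCC/C(C)=C/C[C@@]12C[C@@H](C=O)C(C)(C)[C@@H](C(=O)C(CC(=O)C(C)C)=C1O)C2=O | intermediate (not isolated)
18 | C7-endo 2-[2-(trimethylsilyl)ethoxy]ethenyl bicyclic diketone, enol form | CC(C)=CCC/C(C)=C/C[C@@]12C[C@@H](C=COCC[Si](C)(C)C)C(C)(C)[C@@H](C(=O)C(CC(=O)C(C)C)=C1O)C2=O | intermediate
19 | C7-endo 2-oxoethyl bicyclic diketone, enol form | CC(C)=CCC/C(C)=C/C[C@@]12C[C@@H](CC=O)C(C)(C)[C@@H](C(=O)C(CC(=O)C(C)C)=C1O)C2=O | intermediate (not isolated)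
20 | homoadamantane aldol: C3–C11 bond, C11 carbinol (epimers) | CC(C)=CCC/C(C)=C/C[C@@]12C[C@H]3CC(O)[C@@](CC(=O)C(C)C)(C1=O)C(=O)[C@@H](C2=O)C3(C)C | intermediate
21 | homoadamant-10-ene triketone with 3-methyl-2-oxobutyl on C3 | CC(C)=CCC/C(C)=C/C[C@@]12C[C@H]3/C=C\[C@@](CC(=O)C(C)C)(C1=O)C(=O)[C@@H](C2=O)C3(C)C | intermediate
22 | C13 trimethylsilyl enol ether of 21 (C13=C12) | CC(C)=CCC/C(C)=C/C[C@@]12C[C@H]3/C=C\[C@@](CC(O[Si](C)(C)C)=C(C)C)(C1=O)C(=O)[C@@H](C2=O)C3(C)C | intermediate (not isolated)
23 | C12 bromide of 21 | CC(C)=CCC/C(C)=C/C[C@@]12C[C@H]3/C=C\[C@@](CC(=O)C(C)(C)Br)(C1=O)C(=O)[C@@H](C2=O)C3(C)C | intermediate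
24 | 1-debenzoyl target (C1–H tetraketone) | CC(C)=CCC/C(C)=C/C[C@@]12C[C@H]3C[C@H]4C(C)(C)C(=O)C[C@]4(C1=O)C(=O)[C@@H](C2=O)C3(C)C | intermediate
25 | benzoyl chloride | O=C(Cl)c1ccccc1 | starting material
26 | C13 trimethylsilyl enol ether of 24 (C13=C14) | CC(C)=CCC/C(C)=C/C[C@@]12C[C@H]3C[C@H]4C(C)(C)C(O[Si](C)(C)C)=C[C@]4(C1=O)C(=O)[C@@H](C2=O)C3(C)C | intermediate (not isolated)
27 | 1-benzoyl derivative of 26 | CC(C)=CCC/C(C)=C/C[C@@]12C[C@H]3C[C@H]4C(C)(C)C(O[Si](C)(C)C)=C[C@]4(C1=O)C(=O)[C@@](C(=O)c1ccccc1)(C2=O)C3(C)C | intermediate (not isolated)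
28 | CNP0110281.1 | CC(C)=CCC/C(C)=C/C[C@@]12C[C@H]3C[C@H]4C(C)(C)C(=O)C[C@]4(C1=O)C(=O)[C@@](C(=O)c1ccccc1)(C2=O)C3(C)C | target

**Step count and risks**

Total step count: 14. Longest linear sequence: 14 steps (1 → 28).

Steps most likely to fail:

Step 9 (proposed new method). The released C7-endo aldehyde may enolise back to the exo series, or the ylide may olefinate the side-chain ketone, before the aldehyde is captured.

Step 14. Deprotonation of the bridgehead C1–H may be incomplete in the rigid cage, and the carbanion may be lost by proton transfer before it is acylated. The fallback sets out from 24. Lithium 2,2,6,6-tetramethylpiperidide in the presence of Me3SiCl (in situ quench, then aqueous work-up to return the cyclopentanone) should trap the carbanion as the bridgehead silane F1. Fluoride-triggered desilylative addition to benzaldehyde with Bu4N+ Ph3SiF2− should give the C1 phenylcarbinol F2 (epimers), and Dess–Martin oxidation returns to the route at 28.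

Step 3. The β,β-disubstituted enal may add too slowly on the chiral Lewis acid, so that protodesilylation of the diene competes and facial selectivity erodes. The fallback sets out from 4 and 5. A racemic cycloaddition promoted by Me2AlCl in CH2Cl2 at −78 → −20 °C should give the racemic ring B aldehyde F3, and NaBH4 reduction gives the racemic alcohol F4. Preparative chromatography on a chiral stationary phase separates the enantiomers; the (S)-enantiomer is 7, where the route resumes.

**Further compounds**

F1 | step 14 | 1-(trimethylsilyl) derivative of 24 | CC(C)=CCC/C(C)=C/C[C@@]12C[C@H]3C[C@H]4C(C)(C)C(=O)C[C@]4(C1=O)C(=O)[C@@]([Si](C)(C)C)(C2=O)C3(C)C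
F2 | step 14 | 1-[hydroxy(phenyl)methyl] derivative of 24 | CC(C)=CCC/C(C)=C/C[C@@]12C[C@H]3C[C@H]4C(C)(C)C(=O)C[C@]4(C1=O)C(=O)[C@@](C(O)c1ccccc1)(C2=O)C3(C)C
F3 | step 3 | racemic 3-geranyl-6,6-dimethyl-4-(triisopropylsilyloxy)cyclohex-3-ene-1-carbaldehyde | CC(C)=CCC/C(C)=C/CC1=C(O[Si](C(C)C)(C(C)C)C(C)C)CC(C)(C)C(C=O)C1
F4 | step 3 | racemic [3-geranyl-6,6-dimethyl-4-(triisopropylsilyloxy)cyclohex-3-en-1-yl]methanol | CC(C)=CCC/C(C)=C/CC1=C(O[Si](C(C)C)(C(C)C)C(C)C)CC(C)(C)C(CO)C1
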